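**Strategy.** The route rests on cutting the C5–C6 bond of the cyclohexanone ring (C1, C8, C7, C6, C5, C9), which unfolds the bicyclo[3.3.1]nonane into a dearomatized acylphloroglucinol. A catalytic enantioselective Claisen shift first moves a 2-formylprenyl unit from O2 to the prenyl-bearing C1 of a flat aryl ether (C1–C8 bond, C1 stereocentre). The key step then exploits the 1,3-relationship of C1 and C5 across C9 in ring C1–C2–C3–C4–C5–C9: the nucleophilic C5 of the C5=C9 enol ether adds to C6 of the pendant acrolein, closing the ring and setting C5 and C7 from C1 in one operation; the aroyl group blocks C3. The precursor is a 6,6-disubstituted cyclohexa-2,4-dienone.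

Key step: step 13

Numbering: C1–C9 follow the bicyclo[3.3.1]nonane numbering of the target (C1 prenyl bridgehead, C3 aroyl carbon, C5 lavandulyl bridgehead, C6 ring CH2, C7 ring CH, C8 CMe2, C9 bridging C=O) and are kept for the same atoms in the aromatic precursors.

Assumption: (R)-lavandulol is bought as the single enantiomer, and step 12 is written for the ligand enantiomer that gives the (R)-configured C1.

Step 1
Reactants: 1 vanillic acid
Product: 2 3-methoxy-4-(pivaloyloxy)benzoic acid
Conditions: PivCl (1.1 equiv), 2 M NaOH, THF–H2O, 0 °C; then 1 M HCl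
Reagents that add atoms: pivaloyl chloride, CC(C)(C)C(=O)Cl
Why: Schotten–Baumann acylation of the phenoxide should give a hindered aryl pivalate that survives every later step until the final hydroxide treatment.

Step 2
Reactants: 2 3-methoxy-4-(pivaloyloxy)benzoic acid; 3 3,5-dimethoxyphenol
Product: 5 (2-hydroxy-4,6-dimethoxyphenyl)[3-methoxy-4-(pivaloyloxy)phenyl]methanone, via acid chloride 4 (not isolated)
Conditions: (COCl)2, cat. DMF, CH2Cl2, rt, evaporate; then 3, TiCl4, CH2Cl2, 0 °C to rt
Reagents that add atoms: none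
Why: Friedel–Crafts acylation in which the titanium phenoxide should direct the acyl group ortho to the free OH (C3) and not between the two methoxy groups, leaving O2 as the only free phenol.

Step 3
Reactants: 5 (2-hydroxy-4,6-dimethoxyphenyl)[3-methoxy-4-(pivaloyloxy)phenyl]methanone
Product: 6 (2-hydroxy-3-iodo-4,6-dimethoxyphenyl)[3-methoxy-4-(pivaloyloxy)phenyl]methanone
Conditions: BnMe3N·ICl2, NaHCO3, CH2Cl2–MeOH, rt
Reagents that add atoms: benzyltrimethylammonium dichloroiodate, C[N+](C)(C)Cc1ccccc1.Cl[I-]Cl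
Why: Electrophilic aromatic iodination should go to C1, ortho to the free phenol and less hindered than C5 between two methoxy groups, while the acyl-deactivated vanilloyl ring stays untouched.

Step 4
Reactants: 6 (2-hydroxy-3-iodo-4,6-dimethoxyphenyl)[3-methoxy-4-(pivaloyloxy)phenyl]methanone
Product: 7 (5-bromo-2-hydroxy-3-iodo-4,6-dimethoxyphenyl)[3-methoxy-4-(pivaloyloxy)phenyl]methanone
Conditions: NBS, MeCN, 0 °C
Reagents that add atoms: N-bromosuccinimide, O=C1CCC(=O)N1Br
Why: Electrophilic bromination should take the only remaining position of the electron-rich ring (C5), which gives two halides of different reactivity for two ordered couplings.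

Step 5
Reactants: 7 (5-bromo-2-hydroxy-3-iodo-4,6-dimethoxyphenyl)[3-methoxy-4-(pivaloyloxy)phenyl]methanone
Product: 8 [5-bromo-2-hydroxy-4,6-dimethoxy-3-(3-methylbut-2-en-1-yl)phenyl][3-methoxy-4-(pivaloyloxy)phenyl]methanone
Conditions: tributyl(3-methylbut-2-en-1-yl)stannane, Pd(PPh3)4 (5 mol %), DMF, 80 °C
Reagents that add atoms: tributyl(3-methylbut-2-en-1-yl)stannane, CCCC[Sn](CCCC)(CCCC)CC=C(C)C
Why: Stille coupling; zerovalent palladium should insert into the C–I bond much faster than into the C–Br bond, and the prenyl group should be transferred in its linear form to C1.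

Step 6
Reactants: 9 (R)-lavandulol
Product: 10 (R)-lavandulyl iodide, (3R)-3-(iodomethyl)-2,6-dimethylhepta-1,5-diene
Conditions: I2, PPh3, imidazole, CH2Cl2, 0 °C to rt
Reagents that add atoms: iodine, II
Why: Appel-type iodination at the primary carbon should leave the adjacent bought stereocentre untouched.

Step 7
Reactants: 10 (R)-lavandulyl iodide; 8 [5-bromo-2-hydroxy-4,6-dimethoxy-3-(3-methylbut-2-en-1-yl)phenyl][3-methoxy-4-(pivaloyloxy)phenyl]methanone
Product: 12 {2-hydroxy-4,6-dimethoxy-3-(3-methylbut-2-en-1-yl)-5-[(2S)-5-methyl-2-(prop-1-en-2-yl)hex-4-en-1-yl]phenyl}[3-methoxy-4-(pivaloyloxy)phenyl]methanone, via lavandulylzinc iodide 11 (not isolated)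
Conditions: 10, Zn dust, LiCl, THF, 40 °C; then 8, Pd(OAc)2 (3 mol %), SPhos (6 mol %), THF, rt, slow addition of the zinc reagent
Reagents that add atoms: none
Why: Negishi coupling of a primary alkylzinc reagent with the doubly ortho-substituted aryl bromide should place the lavandulyl group at C5 without touching its β-stereocentre, the free chelated phenol being tolerated under slow addition.

Step 8
Reactants: 13 diethyl isopropylidenemalonate
Product: 14 2-(propan-2-ylidene)propane-1,3-diol
Conditions: i-Bu2AlH (4.4 equiv), CH2Cl2, −78 to 0 °C; Rochelle salt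
Reagents that add atoms: none
Why: 1,2-Reduction of both esters of the alkylidene malonate by the aluminium hydride should give the allylic diol.

Step 9
Reactants: 14 2-(propan-2-ylidene)propane-1,3-diol
Product: 15 2-(hydroxymethyl)-3-methylbut-2-enal
Conditions: activated MnO2, CH2Cl2, rt, stopped at mono-oxidation
Reagents that add atoms: none
Why: Allylic oxidation of one of the two equivalent hydroxymethyl groups should give the enal, whose remaining alcohol is deactivated by the new acceptor group.

Step 10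
Reactants: 15 2-(hydroxymethyl)-3-methylbut-2-enal
Product: 16 2-(bromomethyl)-3-methylbut-2-enal
Conditions: NBS, Me2S, CH2Cl2, −20 to 0 °C
Reagents that add atoms: N-bromosuccinimide, O=C1CCC(=O)N1Br
Why: Corey–Kim bromination should convert the allylic alcohol into the bromide without touching the aldehyde.

Step 11
Reactants: 12 the fully substituted phenol; 16 2-(bromomethyl)-3-methylbut-2-enal
Product: 17 {2-[(2-formyl-3-methylbut-2-en-1-yl)oxy]-4,6-dimethoxy-3-(3-methylbut-2-en-1-yl)-5-[(2S)-5-methyl-2-(prop-1-en-2-yl)hex-4-en-1-yl]phenyl}[3-methoxy-4-(pivaloyloxy)phenyl]methanone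
Conditions: Cs2CO3, DMF, 0 °C to rt
Reagents that add atoms: none
Why: Williamson O-alkylation of the caesium phenoxide in a polar aprotic solvent with a primary allylic bromide should favour the ether over dearomative C-alkylation.

Step 12
Reactants: 17 the O2 allyl aryl ether
Product: 18 (6R)-6-(3-formyl-2-methylbut-3-en-2-yl)-3,5-dimethoxy-2-[3-methoxy-4-(pivaloyloxy)benzoyl]-6-(3-methylbut-2-en-1-yl)-4-[(2S)-5-methyl-2-(prop-1-en-2-yl)hex-4-en-1-yl]cyclohexa-2,4-dien-1-one
Conditions: Cu(OTf)2 (10 mol %), tert-butyl-bis(oxazoline) (11 mol %, as whichever enantiomer delivers the (6R)-dienone), 4 Å MS, CH2Cl2, −20 °C to rt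
Reagents that add atoms: none
Why: Proposed new method: bidentate binding of divalent copper to the ether oxygen O2 and the aroyl carbonyl (six-membered chelate) should polarize the O2–CH2 bond and trigger a chair-like [3,3] shift to C1, the only open ortho terminus because C3 is blocked by the aroyl group, while the 2-formyl group disfavours ionization of the allyl fragment and the ligand shields one arene face so that C1 forms as (R); the closest known reaction types are the copper–bis(oxazoline)-catalyzed enantioselective Claisen rearrangement of 2-alkoxycarbonyl allyl vinyl ethers and chiral-Lewis-acid-catalyzed dearomative Claisen rearrangements of 1-substituted 2-naphthyl allyl ethers that carry a chelating carbonyl group.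

Step 13
Reactants: 18 the (6R)-dienone
Product: 19 (1R,5R,7R)-4-methoxy-3-[3-methoxy-4-(pivaloyloxy)benzoyl]-8,8-dimethyl-1-(3-methylbut-2-en-1-yl)-5-[(2S)-5-methyl-2-(prop-1-en-2-yl)hex-4-en-1-yl]-2,9-dioxobicyclo[3.3.1]non-3-ene-7-carbaldehyde (formyl endo, on the side of the C2–C3–C4 bridge)
Conditions: Me2AlCl (2.5 equiv), CH2Cl2, −78 °C; sat. aq. NH4Cl at −78 °C, then Rochelle salt
Reagents that add atoms: none
Why: Me2AlCl activates the formyl group, C5 of the electron-rich C5=C9 methyl enol ether adds to C6, the resulting C9 methoxycarbenium ion loses its methyl group to chloride as chloromethane, and the aluminium enolate is protonated at C7 on the cold quench. The closest known reaction type is the intramolecular Mukaiyama–Michael addition of an enol ether to an enal, here with the O-methyl loss familiar from electrophile-triggered carbocyclizations of methoxy dienones. The six-membered ring C5–C6–C7–C8–C1–C9 closes in a 6-endo-trig mode at the acceptor alkene (enolendo at the donor). C5 is fixed by geometry, because the chain on C1 can reach C5 only on its own face, and C7 is set by kinetic protonation of the enolate on the exo face, away from the C2–C3–C4 bridge, which leaves the formyl group endo. The step needs C5 rather than C3 to attack and no [3,3] shift of the side chain from C1 to C5; C3 carries the aroyl group and two carbonyl neighbours and is both hindered and electron-poor, and −78 °C keeps the sigmatropic shift and carbonyl–ene reactions of the prenyl groups slow.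

Step 14
Reactants: 19 the bicyclic endo aldehyde
Product: 21 (1R,5R,7S)-7-(2-oxoethyl) analogue of 19, [(1R,5R,7S)-4-methoxy-3-aroyl-8,8-dimethyl-1-prenyl-5-lavandulyl-2,9-dioxobicyclo[3.3.1]non-3-en-7-yl]acetaldehyde, via methyl enol ether 20 (not isolated)
Conditions: Ph3P(CH2OMe)Cl, KHMDS, THF, −78 to 0 °C; then 1 M HCl, THF, rt
Reagents that add atoms: (methoxymethyl)triphenylphosphonium chloride, COC[P+](c1ccccc1)(c1ccccc1)c1ccccc1.[Cl-]; water, O
Why: Wittig methoxymethylenation should take the aldehyde in preference to the hindered or vinylogous ketones, and mild acid hydrolysis of the enol ether gives the one-carbon-longer aldehyde, after which C7 can no longer epimerize.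

Step 15
Reactants: 21 the homologated aldehyde
Product: 22 (1R,5R,7R)-4-methoxy-3-[3-methoxy-4-(pivaloyloxy)benzoyl]-8,8-dimethyl-1,7-bis(3-methylbut-2-en-1-yl)-5-[(2S)-5-methyl-2-(prop-1-en-2-yl)hex-4-en-1-yl]bicyclo[3.3.1]non-3-ene-2,9-dione
Conditions: i-PrPPh3I, n-BuLi, THF, −78 to 0 °C
Reagents that add atoms: isopropyltriphenylphosphonium iodide, CC(C)[P+](c1ccccc1)(c1ccccc1)c1ccccc1.[I-]
Why: Wittig olefination of the unhindered aldehyde with the isopropylidene ylide should complete the C7 prenyl group while the bridging and vinylogous carbonyls stay inert.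

Step 16
Reactants: 22 the 4-O-methyl 4′-O-pivaloyl precursor
Product: 23 target
Conditions: LiOH·H2O, 1,4-dioxane–H2O, 90 °C; then 1 M HCl to pH 5
Reagents that add atoms: lithium hydroxide, [Li+].[OH-]
Why: Hydroxide should cleave the vinylogous methyl ester at C4 by addition–elimination and saponify the aryl pivalate in the same pot, and no stereocentre in the product is acidic.

**Compound list**

1 | vanillic acid (4-hydroxy-3-methoxybenzoic acid) | COc1cc(C(=O)O)ccc1O | starting material
2 | 3-methoxy-4-(pivaloyloxy)benzoic acid | COc1cc(C(=O)O)ccc1OC(=O)C(C)(C)C | intermediate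
3 | 3,5-dimethoxyphenol | COc1cc(O)cc(OC)c1 | starting material
4 | 3-methoxy-4-(pivaloyloxy)benzoyl chloride (not isolated) | COc1cc(C(Cl)=O)ccc1OC(=O)C(C)(C)C | intermediate
5 | (2-hydroxy-4,6-dimethoxyphenyl)[3-methoxy-4-(pivaloyloxy)phenyl]methanone | COc1cc(OC)c(C(=O)c2ccc(OC(=O)C(C)(C)C)c(OC)c2)c(O)c1 | intermediate
6 | (2-hydroxy-3-iodo-4,6-dimethoxyphenyl)[3-methoxy-4-(pivaloyloxy)phenyl]methanone | COc1cc(OC)c(C(=O)c2ccc(OC(=O)C(C)(C)C)c(OC)c2)c(O)c1I | intermediate
7 | (5-bromo-2-hydroxy-3-iodo-4,6-dimethoxyphenyl)[3-methoxy-4-(pivaloyloxy)phenyl]methanone | COc1c(Br)c(OC)c(C(=O)c2ccc(OC(=O)C(C)(C)C)c(OC)c2)c(O)c1I | intermediate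
8 | [5-bromo-2-hydroxy-4,6-dimethoxy-3-(3-methylbut-2-en-1-yl)phenyl][3-methoxy-4-(pivaloyloxy)phenyl]methanone | COc1c(Br)c(OC)c(C(=O)c2ccc(OC(=O)C(C)(C)C)c(OC)c2)c(O)c1CC=C(C)C | intermediate
9 | (R)-lavandulol, (2R)-5-methyl-2-(prop-1-en-2-yl)hex-4-en-1-ol | C=C(C)[C@@H](CC=C(C)C)CO | starting material
10 | (R)-lavandulyl iodide | C=C(C)[C@@H](CC=C(C)C)CI | intermediate
11 | (R)-lavandulylzinc iodide (not isolated) | C=C(C)[C@@H](CC=C(C)C)C[Zn]I | intermediate
12 | {2-hydroxy-4,6-dimethoxy-3-(3-methylbut-2-en-1-yl)-5-[(2S)-5-methyl-2-(prop-1-en-2-yl)hex-4-en-1-yl]phenyl}[3-methoxy-4-(pivaloyloxy)phenyl]methanone | C=C(C)[C@@H](CC=C(C)C)Cc1c(OC)c(CC=C(C)C)c(O)c(C(=O)c2ccc(OC(=O)C(C)(C)C)c(OC)c2)c1OC | intermediate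
13 | diethyl isopropylidenemalonate | CCOC(=O)C(=C(C)C)C(=O)OCC | starting material
14 | 2-(propan-2-ylidene)propane-1,3-diol | CC(C)=C(CO)CO | intermediate
15 | 2-(hydroxymethyl)-3-methylbut-2-enal | CC(C)=C(CO)C=O | intermediate
16 | 2-(bromomethyl)-3-methylbut-2-enal | CC(C)=C(CBr)C=O | intermediate
17 | O2-(2-formyl-3-methylbut-2-en-1-yl) ether of 12 | C=C(C)[C@@H](CC=C(C)C)Cc1c(OC)c(CC=C(C)C)c(OCC(C=O)=C(C)C)c(C(=O)c2ccc(OC(=O)C(C)(C)C)c(OC)c2)c1OC | intermediate
18 | (6R)-6-(3-formyl-2-methylbut-3-en-2-yl)-3,5-dimethoxy-2-[3-methoxy-4-(pivaloyloxy)benzoyl]-6-(3-methylbut-2-en-1-yl)-4-[(2S)-lavandulyl]cyclohexa-2,4-dien-1-one | C=C(C)[C@@H](CC=C(C)C)CC1=C(OC)[C@@](CC=C(C)C)(C(C)(C)C(=C)C=O)C(=O)C(C(=O)c2ccc(OC(=O)C(C)(C)C)c(OC)c2)=C1OC | intermediate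
19 | (1R,5R,7R)-4-methoxy-3-[3-methoxy-4-(pivaloyloxy)benzoyl]-8,8-dimethyl-1-(3-methylbut-2-en-1-yl)-5-[(2S)-lavandulyl]-2,9-dioxobicyclo[3.3.1]non-3-ene-7-carbaldehyde (formyl endo) | C=C(C)[C@@H](CC=C(C)C)C[C@@]12C[C@@H](C=O)C(C)(C)[C@@](CC=C(C)C)(C(=O)C(C(=O)c3ccc(OC(=O)C(C)(C)C)c(OC)c3)=C1OC)C2=O | intermediate
20 | (1R,5R,7S)-7-(2-methoxyethenyl) analogue of 19, E/Z mixture (not isolated) | C=C(C)[C@@H](CC=C(C)C)C[C@@]12C[C@@H](C=COC)C(C)(C)[C@@](CC=C(C)C)(C(=O)C(C(=O)c3ccc(OC(=O)C(C)(C)C)c(OC)c3)=C1OC)C2=O | intermediate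
21 | (1R,5R,7S)-7-(2-oxoethyl) analogue of 19 | C=C(C)[C@@H](CC=C(C)C)C[C@@]12C[C@@H](CC=O)C(C)(C)[C@@](CC=C(C)C)(C(=O)C(C(=O)c3ccc(OC(=O)C(C)(C)C)c(OC)c3)=C1OC)C2=O | intermediate
22 | (1R,5R,7R)-4-methoxy-3-[3-methoxy-4-(pivaloyloxy)benzoyl]-8,8-dimethyl-1,7-bis(3-methylbut-2-en-1-yl)-5-[(2S)-lavandulyl]bicyclo[3.3.1]non-3-ene-2,9-dione | C=C(C)[C@@H](CC=C(C)C)C[C@@]12C[C@@H](CC=C(C)C)C(C)(C)[C@@](CC=C(C)C)(C(=O)C(C(=O)c3ccc(OC(=O)C(C)(C)C)c(OC)c3)=C1OC)C2=O | intermediate
23 | target | C=C(C)[C@@H](CC=C(C)C)C[C@@]12C[C@@H](CC=C(C)C)C(C)(C)[C@@](CC=C(C)C)(C(=O)C(C(=O)c3ccc(O)c(OC)c3)=C1O)C2=O | target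

Total step count: 16. Longest linear sequence: 12 steps (steps 1, 2, 3, 4, 5, 7, 11, 12, 13, 14, 15, 16).

**Steps most likely to fail**

Step 12 (proposed new method). The catalyst may discriminate the two arene faces poorly. The allyl fragment may also ionize, or the side chain may shift onward from C1 to C5. The fallback sets out from 17 and gives up catalyst control. A known achiral lanthanide-catalyzed aromatic Claisen rearrangement (Eu(fod)3, CHCl3, 50 °C) should give 18 together with its C1 epimer, the (6S)-dienone F1. The mixture is taken through the conditions of step 13. Because the side-chain stereocentre is fixed, the all-epimeric bicyclic aldehyde F2 is a diastereomer of 19 and is removed by chromatography. The route is rejoined at 19.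

Step 13 (key step). Ring closure may occur through C3 instead of C5, the protonation at C7 may lose its facial bias, or the endo aldehyde may add transannularly to C3 under the Lewis acid. The fallback sets out from 18 and switches from Lewis-acid to anionic activation. LiI in DMF at 60 °C should remove the vinylogous O-methyl groups (Krapcho-type demethylation). The lithium enolate of the β-triketone then closes the same C5–C6 bond by intramolecular Michael addition, giving after buffered work-up the 4-O-demethyl aldehyde F3. Re-methylation with trimethylsilyldiazomethane (MeOH–toluene, 0 °C) returns 19. The 2-O-methyl regioisomer F4, if formed, is separated and recycled through the LiI treatment. The route is rejoined at 19.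

Step 14. The basic ylide may enolize the hindered endo aldehyde and epimerize C7 before olefination. The fallback sets out from 19 and avoids basic carbanions:
- Vinylmagnesium bromide with CeCl3 (THF, −78 °C) should give the allylic alcohol F5.
- Ac2O, DMAP and pyridine give the acetate F6.
- Pd(PPh3)4 with HCO2NH4 (dioxane, 80 °C) delivers hydride to the substituted allyl terminus and gives the 7-allyl compound F7.
- Cross-metathesis with 2-methyl-2-butene and second-generation Grubbs catalyst (CH2Cl2, 40 °C) converts the allyl into the prenyl group; the isopropenyl and prenyl groups already present should not react.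

The route is rejoined at 22.

**Further compounds**

F1 | step 12 | (6S)-epimer of dienone 18 | C=C(C)[C@@H](CC=C(C)C)CC1=C(OC)[C@](CC=C(C)C)(C(C)(C)C(=C)C=O)C(=O)C(C(=O)c2ccc(OC(=O)C(C)(C)C)c(OC)c2)=C1OC
F2 | step 12 | (1S,5S,7S)-diastereomer of aldehyde 19 with the (2S) side chain | C=C(C)[C@@H](CC=C(C)C)C[C@]12C[C@H](C=O)C(C)(C)[C@](CC=C(C)C)(C(=O)C(C(=O)c3ccc(OC(=O)C(C)(C)C)c(OC)c3)=C1OC)C2=O
F3 | step 13 | 4-O-demethyl analogue of 19 (free C4 enol, same configuration) | C=C(C)[C@@H](CC=C(C)C)C[C@@]12C[C@@H](C=O)C(C)(C)[C@@](CC=C(C)C)(C(=O)C(C(=O)c3ccc(OC(=O)C(C)(C)C)c(OC)c3)=C1O)C2=O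
F4 | step 13 | 2-O-methyl regioisomer of 19 (2-methoxy-4-oxo enone, same spatial configuration) | C=C(C)[C@@H](CC=C(C)C)C[C@@]12C[C@@H](C=O)C(C)(C)[C@@](CC=C(C)C)(C(OC)=C(C(=O)c3ccc(OC(=O)C(C)(C)C)c(OC)c3)C1=O)C2=O
F5 | step 14 | 7-(1-hydroxyprop-2-en-1-yl) analogue of 19 (carbinol epimers) | C=C(C)[C@@H](CC=C(C)C)C[C@@]12C[C@@H](C(O)C=C)C(C)(C)[C@@](CC=C(C)C)(C(=O)C(C(=O)c3ccc(OC(=O)C(C)(C)C)c(OC)c3)=C1OC)C2=O
F6 | step 14 | acetate of F5 | C=C(C)[C@@H](CC=C(C)C)C[C@@]12C[C@@H](C(OC(C)=O)C=C)C(C)(C)[C@@](CC=C(C)C)(C(=O)C(C(=O)c3ccc(OC(=O)C(C)(C)C)c(OC)c3)=C1OC)C2=O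
F7 | step 14 | 7-allyl analogue of 22 | C=C(C)[C@@H](CC=C(C)C)C[C@@]12C[C@@H](CC=C)C(C)(C)[C@@](CC=C(C)C)(C(=O)C(C(=O)c3ccc(OC(=O)C(C)(C)C)c(OC)c3)=C1OC)C2=O
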